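The oxolane is numbered O1, C2 (aryl), C3 (CH2OH), C4 (carbinol), C5. The ring is cut across O1–C2 and C4–C5: C5H2–O1 is formaldehyde, and C2–C3–C4 is a 1,3-zwitterion (benzylic C2 cation stabilised by the 3,4-dioxygenated aryl, C4 malonate anion), i.e. an enantiopure trans donor–acceptor cyclopropane made by organocatalytic cyclopropanation. Its strain-releasing Lewis-acid (3+2) annulation with CH2O forms both bonds at once and, by inversion at C2, delivers the contra-thermodynamic 2,3-cis aryl/CH2OR relationship. The C4 gem-diester is then excised oxidatively to a ketone; the veratryl Grignard adds anti to the two cis substituents, fixing the C4 carbinol, and hydrogenolysis frees the three hydroxyls.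

Key step: step 5

Remark on the chemistry: compound 8 is monomeric formaldehyde, generated by cracking commercial paraformaldehyde just before use; 1, 2, 4, 8 (as paraformaldehyde) and 13 are assumed to be purchased.

Step 1
Reactants: 1 3,4-bis(benzyloxy)benzaldehyde; 2 (triphenylphosphoranylidene)acetaldehyde
Product: 3 (E)-3-[3,4-bis(benzyloxy)phenyl]prop-2-enal
Conditions: toluene, 80 °C
Reagents that add atoms: none
Why: Wittig olefination with the stabilised formylmethylene ylide should give the (E)-enal, and the electron-rich product enal is less electrophilic than 1, which limits a second homologation.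

Step 2
Reactants: 3 (E)-3-[3,4-bis(benzyloxy)phenyl]prop-2-enal; 4 dimethyl bromomalonate
Product: 5 dimethyl (2S,3R)-2-[3,4-bis(benzyloxy)phenyl]-3-formylcyclopropane-1,1-dicarboxylate
Conditions: (S)-α,α-diphenylprolinol trimethylsilyl ether (20 mol %), 2,6-lutidine (1.1 equiv), CH2Cl2, 0 °C → rt
Reagents that add atoms: none
Why: Organocatalytic Michael-initiated ring closure: the bromomalonate adds to the (E)-iminium ion on the face anti to the CPh2OTMS group, which sets the aryl-bearing carbon as S, and 3-exo-tet alkylation of the resulting enamine closes the trans cyclopropane and sets the formyl-bearing carbon.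

Step 3
Reactants: 5 dimethyl (2S,3R)-2-[3,4-bis(benzyloxy)phenyl]-3-formylcyclopropane-1,1-dicarboxylate
Product: 6 dimethyl (2S,3R)-2-[3,4-bis(benzyloxy)phenyl]-3-(hydroxymethyl)cyclopropane-1,1-dicarboxylate
Conditions: NaBH4, MeOH/CH2Cl2, −20 °C; pH 7 buffer
Reagents that add atoms: none
Why: Chemoselective borohydride reduction of the aldehyde beside two methyl esters, with a cold neutral quench so that the new alcohol does not lactonise onto the cis ester.

Step 4
Reactants: 6 dimethyl (2S,3R)-2-[3,4-bis(benzyloxy)phenyl]-3-(hydroxymethyl)cyclopropane-1,1-dicarboxylate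
Product: 7 dimethyl (2S,3R)-2-[3,4-bis(benzyloxy)phenyl]-3-[(benzyloxy)methyl]cyclopropane-1,1-dicarboxylate
Conditions: BnBr, Ag2O, Bu4NI (cat.), CH2Cl2, rt, dark
Reagents that add atoms: benzyl bromide, BrCc1ccccc1
Why: Silver-oxide-mediated Williamson-type O-benzylation needs no free alkoxide, so neither lactonisation nor opening of the donor–acceptor cyclopropane should compete.

Step 5
Reactants: 7 dimethyl (2S,3R)-2-[3,4-bis(benzyloxy)phenyl]-3-[(benzyloxy)methyl]cyclopropane-1,1-dicarboxylate; 8 formaldehyde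
Product: 9 dimethyl (4R,5R)-5-[3,4-bis(benzyloxy)phenyl]-4-[(benzyloxy)methyl]oxolane-3,3-dicarboxylate
Conditions: CH2O (5 equiv, CH2Cl2 solution from freshly cracked paraformaldehyde), Sn(OTf)2 (10 mol %), 4 Å MS, CH2Cl2, −40 → 0 °C
Reagents that add atoms: none
Why: Chelation of Sn(II) by the geminal diester polarises the strained bond between the aryl-bearing carbon and the malonate carbon, the oxygen of CH2O attacks the benzylic carbon in an SN2-like manner with inversion while the malonate leaves as its tin enolate, and collapse of the oxocarbenium/malonate ion pair forms the C–C bond to the former carbonyl carbon. The closest known reaction type is the Lewis-acid-catalysed (3+2) annulation of 2-arylcyclopropane-1,1-diesters with aldehydes, run here with the simplest aldehyde. The oxolane ring is closed by a 5-(enolexo)-endo-trig attack of the malonate carbon on the O-alkylated oxocarbenium carbon, an intramolecular aldol-type ion-pair collapse. The aryl-bearing stereocentre (C5 of 9) is set by stereospecific inversion of the (2S) cyclopropane carbon, the CH2OBn-bearing centre is carried through untouched, so the trans cyclopropane should give the 4,5-cis oxolane, and the diester carbon is not stereogenic. The step needs invertive opening to outrun ionisation to a free benzylic cation and monomeric CH2O to outrun its oligomers; bidentate diester–tin activation, low temperature and the unhindered aldehyde in excess should secure this, and because the CH2OBn-bearing centre is never touched any leakage costs diastereomeric purity only, not enantiopurity.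

Step 6
Reactants: 9 dimethyl (4R,5R)-5-[3,4-bis(benzyloxy)phenyl]-4-[(benzyloxy)methyl]oxolane-3,3-dicarboxylate
Product: 10 (4R,5R)-5-[3,4-bis(benzyloxy)phenyl]-4-[(benzyloxy)methyl]oxolane-3,3-dicarboxylic acid
Conditions: KOH (6 equiv), MeOH/H2O 3:1, 65 °C; then 1 M HCl, 0 °C, pH 2
Reagents that add atoms: potassium hydroxide, [K+].[OH-]
Why: Saponification of the hindered geminal diester; the malonate carbon has no α-hydrogen, so retro-oxa-Michael ring opening is impossible, and the benzyl ethers are inert to hydroxide.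

Step 7
Reactants: 10 (4R,5R)-5-[3,4-bis(benzyloxy)phenyl]-4-[(benzyloxy)methyl]oxolane-3,3-dicarboxylic acid
Product: 12 (4R,5R)-5-[3,4-bis(benzyloxy)phenyl]-4-[(benzyloxy)methyl]oxolan-3-one, via geminal diacetate 11 (not isolated)
Conditions: Pb(OAc)4 (2.5 equiv), pyridine, MeCN, 50 °C; then K2CO3 (0.2 equiv), MeOH, 0 °C, short contact
Reagents that add atoms: lead(IV) acetate, CC(=O)O[Pb](OC(C)=O)(OC(C)=O)OC(C)=O
Why: Kochi-type oxidative bis-decarboxylation of a disubstituted malonic acid with lead tetraacetate should give the ketone acylal, and brief cold methanolysis releases the ketone before its α-stereocentre (C4) can epimerise.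

Step 8
Reactants: 12 (4R,5R)-5-[3,4-bis(benzyloxy)phenyl]-4-[(benzyloxy)methyl]oxolan-3-one; 13 3,4-dimethoxybenzyl chloride
Product: 15 (3R,4R,5R)-5-[3,4-bis(benzyloxy)phenyl]-4-[(benzyloxy)methyl]-3-[(3,4-dimethoxyphenyl)methyl]oxolan-3-ol, via benzylic Grignard reagent 14 (not isolated)
Conditions: 13, Mg, THF, 0 °C; then LaCl3·2LiCl (1 equiv), 12, THF, −78 °C; aq NH4Cl
Reagents that add atoms: none
Why: Grignard 1,2-addition with a lanthanum salt to suppress enolisation; the benzyl nucleophile should attack the carbonyl face opposite the cis CH2OBn and aryl groups, which places the new hydroxyl cis to CH2OBn and sets C3 as R.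

Step 9
Reactants: 15 (3R,4R,5R)-5-[3,4-bis(benzyloxy)phenyl]-4-[(benzyloxy)methyl]-3-[(3,4-dimethoxyphenyl)methyl]oxolan-3-ol
Product: 16 (3R,4R,5R)-5-(3,4-dihydroxyphenyl)-3-[(3,4-dimethoxyphenyl)methyl]-4-(hydroxymethyl)oxolan-3-ol
Conditions: H2 (1 atm), 10% Pd/C, EtOAc/MeOH, rt
Reagents that add atoms: none
Why: Catalytic hydrogenolysis of the three O-benzyl ethers under neutral conditions; the cyclic benzylic C–O bond and the tertiary alcohol react much more slowly and no stereocentre is touched.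

Compound list
1 | 3,4-bis(benzyloxy)benzaldehyde | O=Cc1ccc(OCc2ccccc2)c(OCc2ccccc2)c1 | starting material
2 | (triphenylphosphoranylidene)acetaldehyde | O=CC=P(c1ccccc1)(c1ccccc1)c1ccccc1 | starting material
3 | (E)-3-[3,4-bis(benzyloxy)phenyl]prop-2-enal | O=C/C=C/c1ccc(OCc2ccccc2)c(OCc2ccccc2)c1 | intermediate
4 | dimethyl bromomalonate | COC(=O)C(Br)C(=O)OC | starting material
5 | dimethyl (2S,3R)-2-[3,4-bis(benzyloxy)phenyl]-3-formylcyclopropane-1,1-dicarboxylate | COC(=O)C1(C(=O)OC)[C@H](c2ccc(OCc3ccccc3)c(OCc3ccccc3)c2)[C@H]1C=O | intermediate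
6 | dimethyl (2S,3R)-2-[3,4-bis(benzyloxy)phenyl]-3-(hydroxymethyl)cyclopropane-1,1-dicarboxylate | COC(=O)C1(C(=O)OC)[C@H](c2ccc(OCc3ccccc3)c(OCc3ccccc3)c2)[C@H]1CO | intermediate
7 | dimethyl (2S,3R)-2-[3,4-bis(benzyloxy)phenyl]-3-[(benzyloxy)methyl]cyclopropane-1,1-dicarboxylate | COC(=O)C1(C(=O)OC)[C@H](c2ccc(OCc3ccccc3)c(OCc3ccccc3)c2)[C@H]1COCc1ccccc1 | intermediate
8 | formaldehyde (from paraformaldehyde) | C=O | starting material
9 | dimethyl (4R,5R)-5-[3,4-bis(benzyloxy)phenyl]-4-[(benzyloxy)methyl]oxolane-3,3-dicarboxylate | COC(=O)C1(C(=O)OC)CO[C@@H](c2ccc(OCc3ccccc3)c(OCc3ccccc3)c2)[C@H]1COCc1ccccc1 | intermediate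
10 | (4R,5R)-5-[3,4-bis(benzyloxy)phenyl]-4-[(benzyloxy)methyl]oxolane-3,3-dicarboxylic acid | OC(=O)C1(C(=O)O)CO[C@@H](c2ccc(OCc3ccccc3)c(OCc3ccccc3)c2)[C@H]1COCc1ccccc1 | intermediate
11 | (4R,5R)-5-[3,4-bis(benzyloxy)phenyl]-4-[(benzyloxy)methyl]oxolane-3,3-diyl diacetate | CC(=O)OC1(OC(C)=O)CO[C@@H](c2ccc(OCc3ccccc3)c(OCc3ccccc3)c2)[C@H]1COCc1ccccc1 | intermediate
12 | (4R,5R)-5-[3,4-bis(benzyloxy)phenyl]-4-[(benzyloxy)methyl]oxolan-3-one | O=C1CO[C@@H](c2ccc(OCc3ccccc3)c(OCc3ccccc3)c2)[C@H]1COCc1ccccc1 | intermediate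
13 | 3,4-dimethoxybenzyl chloride | COc1ccc(CCl)cc1OC | starting material
14 | 3,4-dimethoxybenzylmagnesium chloride | COc1ccc(C[Mg]Cl)cc1OC | intermediate
15 | (3R,4R,5R)-5-[3,4-bis(benzyloxy)phenyl]-4-[(benzyloxy)methyl]-3-[(3,4-dimethoxyphenyl)methyl]oxolan-3-ol | COc1ccc(C[C@]2(O)CO[C@@H](c3ccc(OCc4ccccc4)c(OCc4ccccc4)c3)[C@H]2COCc2ccccc2)cc1OC | intermediate
16 | (3R,4R,5R)-5-(3,4-dihydroxyphenyl)-3-[(3,4-dimethoxyphenyl)methyl]-4-(hydroxymethyl)oxolan-3-ol | COc1ccc(C[C@]2(O)CO[C@@H](c3ccc(O)c(O)c3)[C@H]2CO)cc1OC | target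

Total step count: 9. Longest linear sequence: 9 steps (1 → 16).

Steps most likely to fail

Step 5. The strongly cation-stabilising 3,4-bis(benzyloxy)phenyl donor may let the benzylic bond ionise before formaldehyde attacks. That would erode the inversion (leakage into the 2,3-trans series) or lead to β-hydride loss to a styrene, and formaldehyde may oligomerise on the Lewis acid instead of reacting. The fallback sets out from 1 and comes back at 12, closing the ring by O–H insertion instead of cycloaddition. (R)-4-Benzyloxazolidin-2-one is acylated (n-BuLi, 3-(benzyloxy)propanoyl chloride) to (R)-4-benzyl-3-[3-(benzyloxy)propanoyl]oxazolidin-2-one F1. Its dibutylboron (Z)-enolate (Bu2BOTf, i-Pr2NEt, CH2Cl2, −78 °C) adds to 1 in an Evans syn-aldol reaction to give the (2R,3R)-aldol imide F2; a syn aldol corresponds to the cis ring relationship. Silylation (TBSOTf, 2,6-lutidine) should give the silyl ether imide F3, and LiOH/H2O2 cleavage the silyloxy acid F4. Mixed-anhydride activation (i-BuOCOCl, N-methylmorpholine) followed by diazomethane gives the silyloxy diazoketone F5, and buffered fluoride (Bu4NF/AcOH) the hydroxy diazoketone F6. Rh2(OAc)4-catalysed intramolecular O–H insertion under neutral conditions then closes the oxolan-3-one 12.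

Step 7. Lead(IV) may oxidise the electron-rich aryl ethers or benzylic C–H bonds, and the unmasked ketone may epimerise at its α-stereocentre or undergo β-elimination. The fallback sets out from 9 and comes back at 15 without ever passing through a ketone. Krapcho dealkoxycarbonylation (LiCl, wet DMSO, 150 °C) gives the monoester F7 as an inconsequential epimer mixture. Its lithium enolate (LDA, THF, −78 °C) is alkylated with 3,4-dimethoxybenzyl bromide anti to the CH2OBn group to give the quaternary ester F8. DIBAL-H at −78 °C gives the neopentyl aldehyde F9. Baeyer–Villiger oxidation (mCPBA, Na2HPO4, CH2Cl2), in which the tertiary carbon migrates with retention, gives the tertiary formate F10, and K2CO3/MeOH releases 15.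

Step 8. The basic benzylic Grignard reagent may deprotonate instead of add (epimerisation or β-elimination of the ketone), and the electron-rich benzyl chloride may undergo Wurtz coupling while the reagent forms. The fallback sets out from 12 and comes back at 15, making the aryl–CH2 bond instead of the CH2–carbinol bond. Corey–Chaykovsky methylenation with dimethylsulfonium methylide (Me3S+ I−, KHMDS, THF, −10 °C) should deliver CH2 to the same open face and give the spiro-epoxide F11. Copper-catalysed opening at its CH2 terminus with commercial 3,4-dimethoxyphenylmagnesium bromide (CuI 10 mol %, THF, −30 °C) then gives 15.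

Further compounds
F1 | step 5 | (R)-4-benzyl-3-[3-(benzyloxy)propanoyl]oxazolidin-2-one | O=C(CCOCc1ccccc1)N1C(=O)OC[C@H]1Cc1ccccc1
F2 | step 5 | (R)-4-benzyl-3-[(2R,3R)-3-[3,4-bis(benzyloxy)phenyl]-2-[(benzyloxy)methyl]-3-hydroxypropanoyl]oxazolidin-2-one | O[C@@H](c1ccc(OCc2ccccc2)c(OCc2ccccc2)c1)[C@@H](COCc1ccccc1)C(=O)N1C(=O)OC[C@H]1Cc1ccccc1
F3 | step 5 | (R)-4-benzyl-3-[(2R,3R)-3-[3,4-bis(benzyloxy)phenyl]-2-[(benzyloxy)methyl]-3-[(tert-butyldimethylsilyl)oxy]propanoyl]oxazolidin-2-one | CC(C)(C)[Si](C)(C)O[C@@H](c1ccc(OCc2ccccc2)c(OCc2ccccc2)c1)[C@@H](COCc1ccccc1)C(=O)N1C(=O)OC[C@H]1Cc1ccccc1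
F4 | step 5 | (2R,3R)-3-[3,4-bis(benzyloxy)phenyl]-2-[(benzyloxy)methyl]-3-[(tert-butyldimethylsilyl)oxy]propanoic acid | CC(C)(C)[Si](C)(C)O[C@@H](c1ccc(OCc2ccccc2)c(OCc2ccccc2)c1)[C@@H](COCc1ccccc1)C(=O)O
F5 | step 5 | (3R,4R)-4-[3,4-bis(benzyloxy)phenyl]-3-[(benzyloxy)methyl]-4-[(tert-butyldimethylsilyl)oxy]-1-diazobutan-2-one | CC(C)(C)[Si](C)(C)O[C@@H](c1ccc(OCc2ccccc2)c(OCc2ccccc2)c1)[C@@H](COCc1ccccc1)C(=O)C=[N+]=[N-]
F6 | step 5 | (3R,4R)-4-[3,4-bis(benzyloxy)phenyl]-3-[(benzyloxy)methyl]-1-diazo-4-hydroxybutan-2-one | O[C@@H](c1ccc(OCc2ccccc2)c(OCc2ccccc2)c1)[C@@H](COCc1ccccc1)C(=O)C=[N+]=[N-]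
F7 | step 7 | methyl (4R,5R)-5-[3,4-bis(benzyloxy)phenyl]-4-[(benzyloxy)methyl]oxolane-3-carboxylate (C3 epimer mixture) | COC(=O)C1CO[C@@H](c2ccc(OCc3ccccc3)c(OCc3ccccc3)c2)[C@H]1COCc1ccccc1
F8 | step 7 | methyl (3R,4R,5R)-5-[3,4-bis(benzyloxy)phenyl]-4-[(benzyloxy)methyl]-3-[(3,4-dimethoxyphenyl)methyl]oxolane-3-carboxylate | COc1ccc(C[C@]2(C(=O)OC)CO[C@@H](c3ccc(OCc4ccccc4)c(OCc4ccccc4)c3)[C@H]2COCc2ccccc2)cc1OC
F9 | step 7 | (3R,4R,5R)-5-[3,4-bis(benzyloxy)phenyl]-4-[(benzyloxy)methyl]-3-[(3,4-dimethoxyphenyl)methyl]oxolane-3-carbaldehyde | COc1ccc(C[C@]2(C=O)CO[C@@H](c3ccc(OCc4ccccc4)c(OCc4ccccc4)c3)[C@H]2COCc2ccccc2)cc1OC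
F10 | step 7 | (3R,4R,5R)-5-[3,4-bis(benzyloxy)phenyl]-4-[(benzyloxy)methyl]-3-[(3,4-dimethoxyphenyl)methyl]oxolan-3-yl formate | COc1ccc(C[C@]2(OC=O)CO[C@@H](c3ccc(OCc4ccccc4)c(OCc4ccccc4)c3)[C@H]2COCc2ccccc2)cc1OC
F11 | step 8 | (3S,6R,7R)-6-[3,4-bis(benzyloxy)phenyl]-7-[(benzyloxy)methyl]-1,5-dioxaspiro[2.4]heptane | C1[C@]2(O1)CO[C@@H](c1ccc(OCc3ccccc3)c(OCc3ccccc3)c1)[C@H]2COCc1ccccc1
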